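All runs were computed from invented constants; scatter was added.

Teal and red both start from 20 mM of L and differ in the amount of E, 16 mM against 49 mM, and that difference is what I can read.

| flask | L | E | remark | time |
|---|---|---|---|---|
| teal | 20 mM | 16 mM | run made earlier |  |
| red | 20 mM | 49 mM | run made earlier |  |
| north | 20 mM | 12.0 mM |  | 30 h |
| north-east | 20 mM | 40.0 mM |  | 10 h |

| run | time / h | J / % |
|---|---|---|
| teal | 0.667 | 1 |
| teal | 2.00 | 5 |
| teal | 4.00 | 8 |
| teal | 5.00 | 5 |
| teal | 8.00 | 9 |
| teal | 10.0 | 13 |
| red | 0.667 | 2 |
| red | 2.00 | 11 |
| red | 4.00 | 14 |
| red | 5.00 | 19 |
| red | 8.00 | 23 |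
| red | 10.0 | 26 |

(each reading ± 1.5 percentage points)

1. the winner by amount of J, in percent of the L charged; "neither" if no more than 2 percentage points parts them (north / north-east / neither)
2. how much J is there at the end, in percent of the L charged: north
3. how much J is there at the end, in percent of the L charged: north-east

Dividing red's J by teal's J at the same 10.0 h removes time from the comparison, and setting the logarithm of that ratio over the logarithm of the ratio of [E] charged gives the reading 0.619, which I call the E exponent, the power of [E] charged that J follows at a fixed time, an apparent order in E. North-east, with 40.0 mM of E at that same time, must lie above teal's 13% and below red's 26%, and the exponent tightens this bracket to 22.9%. For north, the exponent carries teal down to 12.0 mM and gives 10.9% at 10.0 h, my floor so long as J does not fall, while my ceiling is 32.6%, that pace held for 30 h. The ceiling stands high, because red gains 11% by 2.00 h yet 3 percentage points over its last 2.00 h. The same division along time, red from 5.00 h to 10.0 h, reads 0.453 and puts north near 17.9%, so I commit to north-east, at 22.9% against north's 17.9%, with 2 points as the margin.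

The forecast says “North-east wins clearly.” It gives north 14%, within 10% to 20%, which is inside my bracket but below my 17.9%, and north-east 23%, within 19.5% to 26.5%, which is where I stand too.

The flasks give 17.7% for north and 23.0% for north-east, each inside my bracket, and these steps run in them:

    L + E → X + J (k = 1.30 M⁻¹ h⁻¹)
    E + X ⇌ D, settled at all times (K = 620 M⁻¹)
    2 E → Q (k = 2.20 M⁻¹ h⁻¹)

North-east has moved by 5 points once its E is lowered to 27.0 mM, and the exponent gives a fall of 5 points there. Applied to a neighbour of north charged with 48 mM of E, the exponent lifts north's 17.7% to 41.7%, and that neighbour gives 37.5%.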